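The data stem from a simulated flask for an exercise; noise was put on by code.

The impurity comes first when the next flask is planned: the suspect step free catalyst + impurity → spent catalyst A takes one free catalyst for each impurity. If that step runs through, impurity is its limiting reagent, at 0.14 mM against 0.40 mM of free catalyst. What stays is the working catalyst W = 0.260 mM, the charge of free catalyst less the charge of impurity. The question is whether the recipe is worth running as written.

common to all: left-handed substrate 0.20 M; right-handed substrate 0.20 M; impurity 0.14 mM

| charge | coupling partner | free catalyst | remark | time |
|---|---|---|---|---|
| ash | 0.30 M | 0.40 mM | run made earlier |  |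
| larch | 0.45 M | 0.40 mM | run made earlier |  |
| oak | 0.60 M | 0.60 mM | run made earlier |  |
| flask | 0.600 M | 0.40 mM |  | 2.0 h |

| run | time / min | left-handed product / % | right-handed product / % |
|---|---|---|---|
| ash | 20.0 | 6 | 2 |
| ash | 40.0 | 12 | 4 |
| ash | 50.0 | 11 | 6 |
| ash | 80.0 | 16 | 6 |
| larch | 6.00 | 3 | 3 |
| larch | 12.0 | 4 | 6 |
| larch | 30.0 | 12 | 10 |
| larch | 80.0 | 19 | 10 |
| oak | 10.0 | 9 | 7 |
| oak | 25.0 | 19 | 10 |
| oak | 50.0 | 27 | 16 |
| oak | 80.0 | 28 | 20 |

(standard deviation of a reading: 1.5 percentage points)

- free catalyst is single-handed; left-handed substrate and right-handed substrate are mirror images of each other, charged as a racemate, each of them at the stated concentration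
- on the list of suspects stand: coupling partner + free catalyst + left-handed substrate -> free catalyst + left-handed product; coupling partner + free catalyst + right-handed substrate -> free catalyst + right-handed product; left-handed substrate <-> right-handed substrate; free catalyst + impurity -> spent catalyst A; 2 coupling partner -> self-condensation product; coupling partner + free catalyst -> spent catalyst B
- an excess is the difference of the two amounts in percent of their sum
- an excess is below zero if the other one leads

1. left-handed product and right-handed product together, in percent of the left-handed substrate and right-handed substrate charged together, at 2.0 h
2. excess of left-handed product over right-handed product in the product at 2.0 h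
3. whether the exchange between left-handed substrate and right-handed substrate keeps pace with the reaction: how far the product's excess at 2.0 h gets from its value without exchange to its value with instant exchange (above 80% keeps pace, below 20% hardly takes part, else lags behind)

Oak is the run to scale from, since it carries the same 0.60 M of coupling partner as the flask, with W = 0.460 mM. Let L be minus the natural logarithm of the fraction of substrate unreacted. My working rule is that, at equal charges of partner and substrate and at equal time, L goes with W. Oak's readings give L = 0.562 at 50.0 min and 0.654 at 80.0 min. Carrying that last slope on to 2.0 h gives 0.776, though the slope is rough, given the scatter of 1.5 percentage points on each reading. Scaling by W then gives L = 0.439 for the flask, so my estimate is 35.5% product. That is enough to weigh, so the recipe stays unchanged.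

The forecast, from the same runs, says 32% with excess 31% and exchange that hardly takes part, the product being “nearly plateaued by 2 h”. My figure is higher: I carried the slope of oak's last two readings on to 2.0 h.

The flask gives 40.2% with excess 27.1%, and the exchange lags behind, getting 26% of the way. At 2.00 h the flask holds free catalyst at 64.3%, spent catalyst A at 35.0% and spent catalyst B at 0.737% of the catalyst charged, while W is 65.0% of that charge.

    coupling partner + free catalyst + left-handed substrate → free catalyst + left-handed product (k = 92.0 /M²/min)
    coupling partner + free catalyst + right-handed substrate → free catalyst + right-handed product (k = 47.0 /M²/min)
    left-handed substrate ⇌ right-handed substrate (k = 0.00470 /min)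
    free catalyst + impurity → spent catalyst A (k = 760 /M/min)
    2 coupling partner → self-condensation product (k = 0.0200 /M/min)
    coupling partner + free catalyst → spent catalyst B (k = 3.90 × 10⁻⁴ /M/min)

In the neighbour flask with 8.4 × 10⁻⁵ M of impurity, W = 0.316 mM. Scaling the flask's own L of 0.515 by W gives 46.5% product, and W stands at 79.0% of the catalyst charged. The computed neighbour gives 44.8%, with free catalyst at 78.1%.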